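**Plan** (chroman numbering O1, C2, C3, C4, C4a, C5–C8, C8a; ring A = the phloroglucinol-derived benzene ring, ring C = the pyran ring)
Cuts, in retrosynthetic order: the five protecting groups; the enone C=C of the chalcone arm (crossed aldol); O1–C2 and C3–C4 of ring C together; the aryl–alkyl bond C4a–C4; the allyl–carbinol bond of the side chain.
Enabling feature: O1 on C8a and the benzylic C4 on C4a are ortho neighbours on ring A, the two ends of a latent o-quinone methide O1=C8a–C4a=C4. C2–C3 with the 4-oxyphenyl group on C2 is a polarised styrene, so ring C is their [4+2] adduct. The C8 acetyl group blocks C8, chelates O1–H and lets the C5 oxygen be capped, so only O1 can close.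
Forward: chiral side-chain aldehyde (steps 1–4); union with the acetophenone at C4a–C4 (step 6); ring C from the styrene, which brings in the third aryl group and completes the diarylheptanoid chain (step 8); chalcone arm (step 9); deprotection (step 10).
Stereochemistry: the side-chain carbinol from catalyst-controlled allylation (step 2); C4 from π-facial control by a chiral phosphoric acid in step 8; C2 trans to C4 from the ring-closing transition state (C4 chain pseudo-axial beside the C5 oxygen, aryl equatorial).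

Key step: step 8

Remark: 3-(4-hydroxyphenyl)propan-1-ol, 1-(2,4-dihydroxy-6-methoxyphenyl)ethan-1-one and 4-(methoxymethoxy)benzaldehyde are taken as purchased; the chiral catalyst of step 2 is written as the (S)-antipode, assumed to give the drawn configuration, and the other antipode is used if the sense proves opposite; in step 8 whichever catalyst antipode delivers the drawn configuration is used.

**Step 1**
Reactants: 1 3-(4-hydroxyphenyl)propan-1-ol
Product: 2 3-[4-(methoxymethoxy)phenyl]propan-1-ol
Conditions: MOMCl (1.05 equiv), K2CO3, acetone, 0 °C → rt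
Reagents that add atoms: chloromethyl methyl ether (MOMCl), COCCl
Why: Williamson-type O-alkylation in which the weak base deprotonates only the phenol, so the phenoxide is methoxymethylated and the primary alcohol stays free.

**Step 2**
Reactants: 2 3-[4-(methoxymethoxy)phenyl]propan-1-ol
Product: 4 (3R)-1-[4-(methoxymethoxy)phenyl]hex-5-en-3-ol, via 3-arylpropanal 3 (not isolated)
Conditions: [Ir(cod)Cl]2 (2.5 mol %), (S)-2,2'-bis(diphenylphosphino)-1,1'-binaphthyl (5 mol %), 4-chloro-3-nitrobenzoic acid (10 mol %), Cs2CO3 (20 mol %), allyl acetate, THF, 100 °C (sealed tube)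
Reagents that add atoms: allyl acetate, C=CCOC(C)=O
Why: Iridium-catalysed transfer-hydrogenative carbonyl allylation from the alcohol oxidation level, in which the alcohol is dehydrogenated to aldehyde 3 and this is allylated by the chiral allyliridium species through a closed chair transition state, the ligand setting the (R)-carbinol centre.

**Step 3**
Reactants: 4 (3R)-1-[4-(methoxymethoxy)phenyl]hex-5-en-3-ol
Product: 5 tert-butyl{[(3R)-1-[4-(methoxymethoxy)phenyl]hex-5-en-3-yl]oxy}dimethylsilane
Conditions: TBSCl, imidazole, DMF, rt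
Reagents that add atoms: tert-butyldimethylsilyl chloride (TBSCl), CC(C)(C)[Si](C)(C)Cl
Why: Imidazole-promoted silylation of a secondary alcohol, which leaves the stereocentre untouched and blocks retro-aldol and dehydration pathways of the β-oxygenated aldehyde made next.

**Step 4**
Reactants: 5 tert-butyl{[(3R)-1-[4-(methoxymethoxy)phenyl]hex-5-en-3-yl]oxy}dimethylsilane
Product: 7 (3R)-3-[(tert-butyldimethylsilyl)oxy]-5-[4-(methoxymethoxy)phenyl]pentanal, via secondary ozonide 6 (not isolated)
Conditions: O3, CH2Cl2, −78 °C; then PPh3, −78 °C → rt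
Reagents that add atoms: ozone, [O-][O+]=O
Why: Ozonolysis with reductive work-up cleaves the only C=C bond to the aldehyde, the alkoxy-substituted benzene ring reacting far more slowly at −78 °C.

**Step 5**
Reactants: 8 1-(2,4-dihydroxy-6-methoxyphenyl)ethan-1-one
Product: 9 1-[2-hydroxy-6-methoxy-4-(methoxymethoxy)phenyl]ethan-1-one
Conditions: MOMCl (1.05 equiv), K2CO3, acetone, 0 °C → rt
Reagents that add atoms: chloromethyl methyl ether (MOMCl), COCCl
Why: Selective Williamson etherification, since the 2-hydroxyl is held in a hydrogen bond to the acetyl group and only the 4-hydroxyl is alkylated under weak base.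

**Step 6**
Reactants: 9 1-[2-hydroxy-6-methoxy-4-(methoxymethoxy)phenyl]ethan-1-one; 7 (3R)-3-[(tert-butyldimethylsilyl)oxy]-5-[4-(methoxymethoxy)phenyl]pentanal
Product: 11 1-{3-[(3R)-3-[(tert-butyldimethylsilyl)oxy]-1-hydroxy-5-[4-(methoxymethoxy)phenyl]pentyl]-2-hydroxy-6-methoxy-4-(methoxymethoxy)phenyl}ethan-1-one (both epimers at the benzylic carbinol), via bromomagnesium phenolate 10 (not isolated)
Conditions: EtMgBr (1.0 equiv), Et2O, 0 °C; solvent exchanged for CH2Cl2; 7 (1.2 equiv), rt; then H2O
Reagents that add atoms: none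
Why: ortho-Specific hydroxyalkylation of a magnesium phenoxide (phenol–aldehyde aldol-type C-alkylation through a six-membered magnesium chelate), in which C3 is the only free position ortho to the phenoxide oxygen and the non-coordinating solvent keeps the salicyl alcohol from eliminating; the new benzylic centre is not controlled and is erased in step 8.

**Step 7**
Reactants: 12 4-(methoxymethoxy)benzaldehyde
Product: 13 1-ethenyl-4-(methoxymethoxy)benzene
Conditions: Ph3PCH3Br, KOtBu, THF, 0 °C → rt
Reagents that add atoms: methyltriphenylphosphonium bromide, C[P+](c1ccccc1)(c1ccccc1)c1ccccc1.[Br-]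
Why: Wittig methylenation of a non-enolisable aromatic aldehyde with the unstabilised ylide.

**Step 8**
Reactants: 11 1-{3-[(3R)-3-[(tert-butyldimethylsilyl)oxy]-1-hydroxy-5-[4-(methoxymethoxy)phenyl]pentyl]-2-hydroxy-6-methoxy-4-(methoxymethoxy)phenyl}ethan-1-one; 13 1-ethenyl-4-(methoxymethoxy)benzene
Product: 15 1-[(2R,4R)-4-{(2R)-2-[(tert-butyldimethylsilyl)oxy]-4-[4-(methoxymethoxy)phenyl]butyl}-7-methoxy-5-(methoxymethoxy)-2-[4-(methoxymethoxy)phenyl]-3,4-dihydro-2H-1-benzopyran-8-yl]ethan-1-one (same C4 geometry as the target; the descriptor reads R only because the silyl ether raises the CIP rank of the side chain), via o-quinone methide 14 (not isolated)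
Conditions: 3,3'-bis(2,4,6-triisopropylphenyl)-1,1'-binaphthyl-2,2'-diyl hydrogen phosphate (10 mol %; catalyst antipode chosen for 4R in 15), 13 (3 equiv), 4 Å molecular sieves, toluene, −20 °C → 0 °C
Reagents that add atoms: none
Why: The phosphoric acid ionises the benzylic alcohol of 11 (cation stabilised by the ortho-OH, ortho-OMOM and para-OMe groups) to the hydrogen-bonded o-quinone methide 14, an electron-poor 1-oxadiene O1=C8a–C4a=C4 made more electrophilic by the C8 acetyl group, and the electron-rich styrene 13 adds to it in an asynchronous inverse-electron-demand hetero-Diels–Alder reaction in which the C3–C4 bond runs ahead of the O1–C2 bond. The closest known reaction type is the Brønsted-acid-catalysed [4+2] cycloaddition of o-hydroxybenzyl alcohols with styrenes to 2-arylchromans, including its enantioselective chiral-acid version. Ring C closes by an intermolecular [4π+2π] heterocycloaddition: the CH2 terminus of 13 bonds to C4 and the o-quinone methide oxygen then closes the six-membered ring onto the 4-oxybenzylic carbon C2, which restores the aromaticity of ring A. C4 is set by π-facial selection on 14 inside the chiral ion pair, the catalyst antipode being the one matched with the 1,3-induction from the side-chain silyl ether centre; since that centre is already fixed, any C4 epimer is a diastereomer and separable. C2 is set relative to C4 in the ring closure: the C4 chain must stand pseudo-axial to avoid peri strain with the C5–OMOM group and the aryl group takes the equatorial position, which should give the 2,4-trans chroman, and a cis isomer can drain to trans by reversible C2–O ionisation under the acid. The step needs regio-, site- and chemoselectivity: the polarisation of both partners puts oxygen on the aryl-bearing carbon, the C5 oxygen is capped as a MOM ether so that only the chelated O1–H can become the ring oxygen, and an excess of 13 at low temperature keeps 14 from self-condensation.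

**Step 9**
Reactants: 15 1-[(2R,4R)-4-{(2R)-2-[(tert-butyldimethylsilyl)oxy]-4-[4-(methoxymethoxy)phenyl]butyl}-7-methoxy-5-(methoxymethoxy)-2-[4-(methoxymethoxy)phenyl]-3,4-dihydro-2H-1-benzopyran-8-yl]ethan-1-one; 12 4-(methoxymethoxy)benzaldehyde
Product: 17 (2E)-1-[(2R,4R)-4-{(2R)-2-[(tert-butyldimethylsilyl)oxy]-4-[4-(methoxymethoxy)phenyl]butyl}-7-methoxy-5-(methoxymethoxy)-2-[4-(methoxymethoxy)phenyl]-3,4-dihydro-2H-1-benzopyran-8-yl]-3-[4-(methoxymethoxy)phenyl]prop-2-en-1-one, via aldol adduct 16 (not isolated)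
Conditions: KOH (aq., excess), EtOH, rt
Reagents that add atoms: none
Why: Claisen–Schmidt (crossed aldol) condensation in which the methyl ketone enolate adds to the non-enolisable aldehyde and aldol 16 loses water by E1cB to the conjugated (E)-enone; the MOM and TBS ethers are base-stable, the C2 aryl group carries no free phenol that could open ring C, and no stereocentre lies next to an acidic position.

**Step 10**
Reactants: 17 (2E)-1-[(2R,4R)-4-{(2R)-2-[(tert-butyldimethylsilyl)oxy]-4-[4-(methoxymethoxy)phenyl]butyl}-7-methoxy-5-(methoxymethoxy)-2-[4-(methoxymethoxy)phenyl]-3,4-dihydro-2H-1-benzopyran-8-yl]-3-[4-(methoxymethoxy)phenyl]prop-2-en-1-one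
Product: 18 (2E)-1-[(2R,4S)-5-hydroxy-4-[(2R)-2-hydroxy-4-(4-hydroxyphenyl)butyl]-2-(4-hydroxyphenyl)-7-methoxy-3,4-dihydro-2H-1-benzopyran-8-yl]-3-(4-hydroxyphenyl)prop-2-en-1-one (CNP0102599.2)
Conditions: HCl (about 1 M) in MeOH, 0 °C → rt
Reagents that add atoms: none
Why: Acid-catalysed acetal exchange with methanol removes the four aryl MOM groups and the TBS ether in one mild operation that spares the enone; the geometry at C2 and C4 is untouched and the C4 descriptor reads S again once silicon has left the side-chain oxygen.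

**Compound list**
1 | 3-(4-hydroxyphenyl)propan-1-ol | OCCCc1ccc(O)cc1 | starting material
2 | 3-[4-(methoxymethoxy)phenyl]propan-1-ol | OCCCc1ccc(OCOC)cc1 | intermediate
3 | 3-[4-(methoxymethoxy)phenyl]propanal (not isolated) | O=CCCc1ccc(OCOC)cc1 | intermediate
4 | (3R)-1-[4-(methoxymethoxy)phenyl]hex-5-en-3-ol | C=CC[C@H](O)CCc1ccc(OCOC)cc1 | intermediate
5 | tert-butyl{[(3R)-1-[4-(methoxymethoxy)phenyl]hex-5-en-3-yl]oxy}dimethylsilane | C=CC[C@H](O[Si](C)(C)C(C)(C)C)CCc1ccc(OCOC)cc1 | intermediate
6 | 3-{(2R)-2-[(tert-butyldimethylsilyl)oxy]-4-[4-(methoxymethoxy)phenyl]butyl}-1,2,4-trioxolane (not isolated; both epimers at the ring carbon) | C1(C[C@H](O[Si](C)(C)C(C)(C)C)CCc2ccc(OCOC)cc2)OCOO1 | intermediate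
7 | (3R)-3-[(tert-butyldimethylsilyl)oxy]-5-[4-(methoxymethoxy)phenyl]pentanal | O=CC[C@H](O[Si](C)(C)C(C)(C)C)CCc1ccc(OCOC)cc1 | intermediate
8 | 1-(2,4-dihydroxy-6-methoxyphenyl)ethan-1-one | CC(=O)c1c(O)cc(O)cc1OC | starting material
9 | 1-[2-hydroxy-6-methoxy-4-(methoxymethoxy)phenyl]ethan-1-one | CC(=O)c1c(O)cc(OCOC)cc1OC | intermediate
10 | bromomagnesium 2-acetyl-3-methoxy-5-(methoxymethoxy)phenolate (not isolated) | CC(=O)c1c(O[Mg]Br)cc(OCOC)cc1OC | intermediate
11 | 1-{3-[(3R)-3-[(tert-butyldimethylsilyl)oxy]-1-hydroxy-5-[4-(methoxymethoxy)phenyl]pentyl]-2-hydroxy-6-methoxy-4-(methoxymethoxy)phenyl}ethan-1-one (both epimers at C1 of the pentyl chain) | CC(=O)c1c(O)c(C(O)C[C@H](O[Si](C)(C)C(C)(C)C)CCc2ccc(OCOC)cc2)c(OCOC)cc1OC | intermediate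
12 | 4-(methoxymethoxy)benzaldehyde | O=Cc1ccc(OCOC)cc1 | starting material
13 | 1-ethenyl-4-(methoxymethoxy)benzene | C=Cc1ccc(OCOC)cc1 | intermediate
14 | 2-acetyl-6-{(3R)-3-[(tert-butyldimethylsilyl)oxy]-5-[4-(methoxymethoxy)phenyl]pentylidene}-3-methoxy-5-(methoxymethoxy)cyclohexa-2,4-dien-1-one (not isolated; alkylidene geometry not fixed) | CC(=O)C1=C(OC)C=C(OCOC)C(=CC[C@H](O[Si](C)(C)C(C)(C)C)CCc2ccc(OCOC)cc2)C1=O | intermediate
15 | 1-[(2R,4R)-4-{(2R)-2-[(tert-butyldimethylsilyl)oxy]-4-[4-(methoxymethoxy)phenyl]butyl}-7-methoxy-5-(methoxymethoxy)-2-[4-(methoxymethoxy)phenyl]-3,4-dihydro-2H-1-benzopyran-8-yl]ethan-1-one | COc1cc(OCOC)c2c(c1C(C)=O)O[C@@H](c1ccc(OCOC)cc1)C[C@@H]2C[C@H](O[Si](C)(C)C(C)(C)C)CCc1ccc(OCOC)cc1 | intermediate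
16 | 1-[(2R,4R)-4-{(2R)-2-[(tert-butyldimethylsilyl)oxy]-4-[4-(methoxymethoxy)phenyl]butyl}-7-methoxy-5-(methoxymethoxy)-2-[4-(methoxymethoxy)phenyl]-3,4-dihydro-2H-1-benzopyran-8-yl]-3-hydroxy-3-[4-(methoxymethoxy)phenyl]propan-1-one (not isolated; both carbinol epimers) | COc1cc(OCOC)c2c(c1C(=O)CC(O)c1ccc(OCOC)cc1)O[C@@H](c1ccc(OCOC)cc1)C[C@@H]2C[C@H](O[Si](C)(C)C(C)(C)C)CCc1ccc(OCOC)cc1 | intermediate
17 | (2E)-1-[(2R,4R)-4-{(2R)-2-[(tert-butyldimethylsilyl)oxy]-4-[4-(methoxymethoxy)phenyl]butyl}-7-methoxy-5-(methoxymethoxy)-2-[4-(methoxymethoxy)phenyl]-3,4-dihydro-2H-1-benzopyran-8-yl]-3-[4-(methoxymethoxy)phenyl]prop-2-en-1-one | COc1cc(OCOC)c2c(c1C(=O)/C=C/c1ccc(OCOC)cc1)O[C@@H](c1ccc(OCOC)cc1)C[C@@H]2C[C@H](O[Si](C)(C)C(C)(C)C)CCc1ccc(OCOC)cc1 | intermediate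
18 | (2E)-1-[(2R,4S)-5-hydroxy-4-[(2R)-2-hydroxy-4-(4-hydroxyphenyl)butyl]-2-(4-hydroxyphenyl)-7-methoxy-3,4-dihydro-2H-1-benzopyran-8-yl]-3-(4-hydroxyphenyl)prop-2-en-1-one | COc1cc(O)c2c(c1C(=O)/C=C/c1ccc(O)cc1)O[C@@H](c1ccc(O)cc1)C[C@@H]2C[C@H](O)CCc1ccc(O)cc1 | target

**Step count**
Total: 10 steps. Longest linear sequence: 8 steps (steps 1, 2, 3, 4, 6, 8, 9, 10; compounds 1 → 2 → 4 → 5 → 7 → 11 → 15 → 17 → 18).

**Steps most likely to fail**

(a) Step 8. The π-facial selection on the o-quinone methide at C4 may be weak or mismatched. The styrene may also be too feeble a partner, so that the o-quinone methide oligomerises or the styrene polymerises under acid.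

(b) Step 6. The chelated, acyl-deactivated phenoxide may add sluggishly to the aldehyde, the product may ionise and capture a second arene, and the β-silyloxy aldehyde may eliminate under the Lewis-acidic conditions. The fallback sets out from 9 and 7 and delivers the aldehyde inside a covalent aryl borate instead of a magnesium chelate. With PhB(OH)2 and catalytic propanoic acid in toluene under azeotropic water removal it should give the isolable cyclic boronate 1-[4-{(2R)-2-[(tert-butyldimethylsilyl)oxy]-4-[4-(methoxymethoxy)phenyl]butyl}-7-methoxy-5-(methoxymethoxy)-2-phenyl-4H-1,3,2-benzodioxaborinin-8-yl]ethan-1-one F1. In F1 both the phenol and the benzylic oxygen are masked, so over-reaction is excluded. Transesterification of F1 with 2,2-dimethylpropane-1,3-diol releases the salicyl alcohol, and the route is rejoined at 11.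

(c) Step 10. Under protic acid the C2–O1 bond (a 4-oxybenzylic ether with an acyl-phenoxide leaving group) may ionise, with loss of configuration at C2 or capture of the cation by methanol or by the side-chain hydroxyl. The fallback sets out from 17 and removes the acetals by aprotic silyl transfer. Et3SiOSO2CF3 with 2,2'-bipyridyl in CH2Cl2 at 0 °C should convert the four aryl MOM ethers into triethylsilyl ethers, giving (2E)-1-[(2R,4R)-4-{(2R)-2-[(tert-butyldimethylsilyl)oxy]-4-[4-(triethylsilyloxy)phenyl]butyl}-7-methoxy-5-(triethylsilyloxy)-2-[4-(triethylsilyloxy)phenyl]-3,4-dihydro-2H-1-benzopyran-8-yl]-3-[4-(triethylsilyloxy)phenyl]prop-2-en-1-one F2. HF·pyridine buffered with pyridine in THF then removes all five silyl groups, and the route is rejoined at 18.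

**Further compounds**
F1 | step 6 | 1-[4-{(2R)-2-[(tert-butyldimethylsilyl)oxy]-4-[4-(methoxymethoxy)phenyl]butyl}-7-methoxy-5-(methoxymethoxy)-2-phenyl-4H-1,3,2-benzodioxaborinin-8-yl]ethan-1-one (both epimers at C4 of the boron heterocycle) | CC(=O)c1c2OB(c3ccccc3)OC(C[C@H](O[Si](C)(C)C(C)(C)C)CCc3ccc(OCOC)cc3)c2c(OCOC)cc1OC
F2 | step 10 | (2E)-1-[(2R,4R)-4-{(2R)-2-[(tert-butyldimethylsilyl)oxy]-4-[4-(triethylsilyloxy)phenyl]butyl}-7-methoxy-5-(triethylsilyloxy)-2-[4-(triethylsilyloxy)phenyl]-3,4-dihydro-2H-1-benzopyran-8-yl]-3-[4-(triethylsilyloxy)phenyl]prop-2-en-1-one | COc1cc(O[Si](CC)(CC)CC)c2c(c1C(=O)/C=C/c1ccc(O[Si](CC)(CC)CC)cc1)O[C@@H](c1ccc(O[Si](CC)(CC)CC)cc1)C[C@@H]2C[C@H](O[Si](C)(C)C(C)(C)C)CCc1ccc(O[Si](CC)(CC)CC)cc1
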